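Follow the target through four flasks that differ in their charge of protic impurity.

    other conformer + protic impurity → quenched substrate (k1 = 1.27 L mol⁻¹ s⁻¹)
    other conformer ⇌ third conformer (K2 = 1.63, k2 = 0.0280 s⁻¹)
    starting material → target (k3 = 0.0585 s⁻¹)
    third conformer → third product (k4 = 0.0443 s⁻¹)
    starting material ⇌ other conformer (K5 = 1.46, k5 = 0.0151 s⁻¹)
    other conformer → isomer of the product (k6 = 0.246 s⁻¹)
    starting material ⇌ dormant form (K7 = 15, k7 = 0.0114 s⁻¹)

| flask | starting material | protic impurity | time |
|---|---|---|---|
| teal | 0.10 M | 0.0100 M | 40 s |
| ochre | 0.10 M | 0.0200 M | 40 s |
| green | 0.10 M | 0.0400 M | 40 s |
| red | 0.10 M | 0.0800 M | 40 s |

1. [target] at the end for teal, ochre, green, red, in this order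
2. the course of these numbers from the first flask to the last (hardly changes / falls, then rises / falls all the way / rises, then falls / rises all the way)

- "hardly changes" means that all values lie within two and a half points (for a concentration: within two and a half percent of the largest)
- run time (teal): 40 s

Target is made from starting material, while the impurity attacks other conformer, so the impurity can reach target through one door: other conformer going back to starting material. We therefore carry a ratio of rates in which time drops out. The back constant of that step is the forward constant over its equilibrium constant, 0.0103 s⁻¹. In teal the other exits, to isomer, third conformer and quench (impurity held at its charge, pseudo-first-order, and third conformer counted as an exit), sum to 0.287 s⁻¹. Back constant over back constant plus exits gives 3.48% for teal: this is the return share ρ, the chance that a molecule of other conformer goes back to starting material.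

Now the ladder, fastest first. Other conformer in teal has a half-life of 2.33 s, shorter than the 8.15 s of starting material, so it should stay a trace intermediate. Starting material then drains over 4.91 half-lives in 40 s, and the direct share to target, the selectivity σ, is 68.8%. That gives 0.0665 M by the direct route in teal. Slower still, quench by itself has a half-life of 55 s in teal, longer than the life of other conformer, and dormant form returns with a half-life of 912 s, longer than the run.

By our reckoning from the forward constants, a share of 17.8% of the starting material charged enters other conformer. The return route is that share times ρ times σ, which in teal carries 4.26 × 10⁻⁴ M, or 0.640% of the direct amount. We commit to a row that hardly changes.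

The forecast says the same: it gives 0.067 M for teal and 0.0668 M for red, and its row hardly changes, since “raising the impurity trims target by only a fraction of a percent”.

The simulation gives 0.0670 M, 0.0670 M, 0.0670 M and 0.0669 M for teal, ochre, green and red, so the row hardly changes. At the end, red holds 4.47% of the starting material charged as quenched substrate, against 0.717% in teal. For red the exits sum to 0.376 s⁻¹, so ρ falls to 2.68%, below teal's. By our reckoning, the return route in red carries 3.28 × 10⁻⁴ M, which is 9.81 × 10⁻⁵ M less than in teal.

All constants belong to no real substance; the flask was simulated.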